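**Strategy**

Numbering: C1 geranyl bridgehead, C2 to C4 the aroylated diketone bridge, C5 prenyl bridgehead, C6 gem-dimethyl carbon, C7, C8, C9 bridging ketone; ring A is C1-C8-C7-C6-C5-C9. The route rests on cutting C1-C8. The feature used is the C9 carbonyl clamped between both bridgeheads, the mark of a semipinacol shift. In one operation a hypervalent iodine oxidant makes C1 of a cis-fused hydroxy hydrindanedione electron-poor, C8 moves from the C9 carbinol to C1, the cyclopentane grows into ring A, and the C9 ketone and C1 stereocentre appear. The precursor already holds C5, C6 and C7, set on a cyclopentenone by cuprate addition and diketene annulation.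

Key step: step 9

Assumption: the enolised 3-aroyl-2,4-dione of the target equilibrates among its tautomers, so the tautomer written in the target SMILES stands for all of them.

Remark: C1 to C9 as defined above are used for all bicyclic compounds; monocyclic cyclopentenes carry their own ring numbers.

**Route**

Step 1
Reactants: 1 cyclopentane-1,3-dione; 2 prenyl bromide (1-bromo-3-methylbut-2-ene)
Product: 3 2-(3-methylbut-2-en-1-yl)cyclopentane-1,3-dione (mainly enol)
Conditions: KOH (1 equiv), H2O, 0 °C to rt; then HCl to pH 2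
Reagents that add atoms: none
Why: C-alkylation of a cyclic 1,3-dione enolate by an allylic bromide in water, where solvation of the enolate oxygens steers the soft electrophile to C2; the acidic mono-alkylated dione is recovered on acidification.

Step 2
Reactants: 3 2-(3-methylbut-2-en-1-yl)cyclopentane-1,3-dione
Product: 4 3-methoxy-2-(3-methylbut-2-en-1-yl)cyclopent-2-en-1-one
Conditions: TMSCHN2, MeOH/PhMe, 0 °C to rt
Reagents that add atoms: (trimethylsilyl)diazomethane, C[Si](C)(C)C=[N+]=[N-]
Why: O-methylation of the vinylogous acid by TMSCHN2 in methanol; the dione is symmetric so only one enol ether can form, and the acid-free medium keeps the prenyl alkene from cyclising onto the enol oxygen.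

Step 3
Reactants: 4 3-methoxy-2-(3-methylbut-2-en-1-yl)cyclopent-2-en-1-one; 5 RAMP, (R)-1-amino-2-(methoxymethyl)pyrrolidine
Product: 6 (E)-RAMP hydrazone of 4 (C1=N; N-N bond anti to C2)
Conditions: RAMP (1.3 equiv), cat. PPTS, 4 Å MS, PhMe, 80 °C
Reagents that add atoms: none
Why: Hydrazone condensation of an alpha-effect amine at the C1 carbonyl of a 3-alkoxyenone, the same mode by which such vinylogous esters give oximes and sulfonylhydrazones; the amino group settles anti to the substituted C2, which is the geometry the alkylation needs.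

Step 4
Reactants: 6 (E)-RAMP hydrazone of 4; 2 prenyl bromide
Product: 8 (E)-RAMP hydrazone of (5S)-3-methoxy-2,5-bis(3-methylbut-2-en-1-yl)cyclopent-2-en-1-one, via lithium azaenolate 7 (not isolated)
Conditions: LiN(iPr)2, THF, −78 to 0 °C; prenyl bromide, −100 °C to rt
Reagents that add atoms: none
Why: Enders hydrazone alkylation: kinetic deprotonation at C5 gives a lithium azaenolate held rigid by chelation to the methoxymethyl arm and prenyl bromide enters on the open face, so the (R)-auxiliary should set C5 as S (the (S)-auxiliary is known to give the R series with cyclic ketones).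

Step 5
Reactants: 8 (E)-RAMP hydrazone of (5S)-3-methoxy-2,5-bis(3-methylbut-2-en-1-yl)cyclopent-2-en-1-one
Product: 9 (S)-3-methoxy-2,5-bis(3-methylbut-2-en-1-yl)cyclopent-2-en-1-one
Conditions: CuCl2, THF/H2O, pH 7 phosphate buffer, rt; aq. NH3 wash
Reagents that add atoms: water, O
Why: CuCl2-assisted hydrolysis of the dialkylhydrazone at neutral pH, mild enough to leave the methyl enol ether, both alkenes and the enolisable C5 stereocentre untouched while releasing the auxiliary for recovery.

Step 6
Reactants: 9 (S)-3-methoxy-2,5-bis(3-methylbut-2-en-1-yl)cyclopent-2-en-1-one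
Product: 11 (S)-3-methyl-2,4-bis(3-methylbut-2-en-1-yl)cyclopent-2-en-1-one, via tertiary allylic alcohol 10 (not isolated)
Conditions: MeLi, THF, −78 °C; then 1 M HCl, 0 °C to rt
Reagents that add atoms: methyllithium, [Li]C; water, O
Why: Stork-Danheiser carbonyl transposition: 1,2-addition of MeLi to the vinylogous ester, then acid ionises the tertiary allylic alcohol to a methoxy-stabilised cation that water captures at C3, giving the beta-methyl enone with the stereocentre (now C4) carried through unchanged.

Step 7
Reactants: 11 (S)-3-methyl-2,4-bis(3-methylbut-2-en-1-yl)cyclopent-2-en-1-one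
Product: 12 (S)-3,3-dimethyl-2,4-bis(3-methylbut-2-en-1-yl)-1-(trimethylsilyloxy)cyclopent-1-ene
Conditions: Me2CuLi, TMSCl, THF/Et2O, −78 to −20 °C; Et3N, pentane/aq. NaHCO3 work-up
Reagents that add atoms: lithium dimethylcuprate, [Li+].C[Cu-]C; chlorotrimethylsilane, C[Si](C)(C)Cl
Why: Silyl chloride-accelerated Gilman conjugate addition to the beta-methyl enone builds the gem-dimethyl carbon (no new stereocentre) and freezes the enolate as the single regioisomeric silyl enol ether with the double bond towards the prenyl-bearing carbon.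

Step 8
Reactants: 12 (S)-3,3-dimethyl-2,4-bis(3-methylbut-2-en-1-yl)-1-(trimethylsilyloxy)cyclopent-1-ene; 13 diketene (4-methyleneoxetan-2-one)
Product: 16 (2S,3aR,7aS)-7a-hydroxy-3,3-dimethyl-2,3a-bis(3-methylbut-2-en-1-yl)hexahydroindane-4,6-dione (cis-fused; OH and both prenyl groups on one face), via lithium enolate 14 (not isolated), via acylated lithium enolate 15 (not isolated)
Conditions: MeLi (1.05 equiv), THF, 0 °C; diketene, −78 to −40 °C; AcOH quench
Reagents that add atoms: none
Why: Regiospecific lithium enolate generation from the silyl enol ether with MeLi, C-acylation by diketene with lactone opening to a methyl ketone enolate, and 6-(enolendo)-exo-trig aldol closure onto the ring carbonyl (diketene annulation); acylation anti to the C4 prenyl group sets the quaternary carbon, and the aldol can only give the cis ring fusion.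

Step 9
Reactants: 16 (2S,3aR,7aS)-7a-hydroxy-3,3-dimethyl-2,3a-bis(3-methylbut-2-en-1-yl)hexahydroindane-4,6-dione
Product: 17 (1R,5S,7S)-6,6-dimethyl-5,7-bis(3-methylbut-2-en-1-yl)bicyclo[3.3.1]nonane-2,4,9-trione (C7 prenyl anti to the C2-C4 bridge)
Conditions: PhI(OAc)2, KOH, MeOH, 0 °C to rt; dil. HCl work-up
Reagents that add atoms: none
Why: The diketone enolate of 16 is captured by PhI(OMe)2 formed in the flask, at C3 or through the extended enolate at C1; tautomerisation towards C1 puts the aryl-iodanyl leaving group in allylic relation to C1, and the C9 alkoxide then pushes the C9-C8 bond onto C1 as iodobenzene leaves, a vinylogous semipinacol 1,2-shift. The closest known reaction type is the hypervalent iodine oxidative rearrangement of enolisable ketones, and specifically the oxidative ring expansion of diketene-annulated hydroxy hydrindanediones to bicyclo[3.3.1]nonane-2,4,9-triones. Ring A (C1-C8-C7-C6-C5-C9) is closed not end to end but by one-carbon ring enlargement: the cyclopentane bond C9-C8 is traded for C1-C8 through a three-centre suprafacial shift with retention at C8, ring B stays intact and C9 becomes the ketone. The only new stereocentre, C1, is set by the substrate, because C8 can reach C1 only across the face of ring B on which it already sits in the cis-fused bicycle, so C1 follows from C9 and C5. The selectivity needed is migration of C8 rather than C5 or epoxide closure by oxygen: the cis fusion allows a conformer in which the exocyclic C9-C8 bond is axial on ring B and parallel to the p-orbital at C1, whereas C9-C5 is a ring bond near the nodal plane, and KOH supplies the alkoxide push.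

Step 10
Reactants: 17 (1R,5S,7S)-6,6-dimethyl-5,7-bis(3-methylbut-2-en-1-yl)bicyclo[3.3.1]nonane-2,4,9-trione
Product: 18 2-methoxy-6,6-dimethyl-5,7-bis(3-methylbut-2-en-1-yl)bicyclo[3.3.1]non-2-ene-4,9-dione (C1/C5/C7 configured as in 17)
Conditions: TMSCHN2, MeOH/PhMe, 0 °C
Reagents that add atoms: (trimethylsilyl)diazomethane, C[Si](C)(C)C=[N+]=[N-]
Why: O-methylation of the vinylogous acid with TMSCHN2; the oxygen on C2 next to the C1-H bridgehead is far more accessible than the one on C4, which is flanked by quaternary C5 and the C6 methyls, so the 2-methoxy enone should dominate and the minor 4-methoxy isomer is removed by chromatography.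

Step 11
Reactants: 18 2-methoxy-6,6-dimethyl-5,7-bis(3-methylbut-2-en-1-yl)bicyclo[3.3.1]non-2-ene-4,9-dione; 19 geranyl bromide
Product: 21 1-[(2E)-3,7-dimethylocta-2,6-dien-1-yl]-2-methoxy-6,6-dimethyl-5,7-bis(3-methylbut-2-en-1-yl)bicyclo[3.3.1]non-2-ene-4,9-dione (C1/C5/C7 as in the target), via bridgehead lithium compound 20 (not isolated)
Conditions: LiN(iPr)2, THF, −78 °C; geranyl bromide, −78 to 0 °C
Reagents that add atoms: none
Why: Bridgehead lithiation-alkylation as established for bicyclo[3.3.1]nonane trione enol ethers: C1-H is acidified by the C9 ketone and the adjacent alkoxy-substituted sp2 carbon, the carbanion is held in place by the cage and is alkylated with retention by the allylic bromide, while C3-H resists LiN(iPr)2 at this temperature.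

Step 12
Reactants: 22 3,4-dihydroxybenzoic acid
Product: 23 tert-butyldimethylsilyl 3,4-bis(tert-butyldimethylsilyloxy)benzoate
Conditions: TBSCl (3.5 equiv), imidazole, DMF, rt
Reagents that add atoms: tert-butyldimethylsilyl chloride, CC(C)(C)[Si](C)(C)Cl
Why: Exhaustive silylation of both phenols and the carboxylic acid with TBSCl and imidazole (standard silyl ether and silyl ester formation).

Step 13
Reactants: 23 tert-butyldimethylsilyl 3,4-bis(tert-butyldimethylsilyloxy)benzoate
Product: 24 3,4-bis(tert-butyldimethylsilyloxy)benzoyl chloride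
Conditions: (COCl)2, cat. DMF, CH2Cl2, 0 °C to rt
Reagents that add atoms: oxalyl chloride, ClC(=O)C(Cl)=O
Why: Conversion of the silyl ester into the acid chloride by the Vilsmeier reagent from oxalyl chloride and DMF, a neutral acyl chloride synthesis that liberates TBSCl and no HCl, so the aryl silyl ethers stay on.

Step 14
Reactants: 21 1-geranyl-2-methoxy enone; 24 3,4-bis(tert-butyldimethylsilyloxy)benzoyl chloride
Product: 26 3-[3,4-bis(tert-butyldimethylsilyloxy)benzoyl]-1-[(2E)-3,7-dimethylocta-2,6-dien-1-yl]-2-methoxy-6,6-dimethyl-5,7-bis(3-methylbut-2-en-1-yl)bicyclo[3.3.1]non-2-ene-4,9-dione, via C3 lithio compound 25 (not isolated)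
Conditions: lithium 2,2,6,6-tetramethylpiperidide, THF, −78 °C; then 24, −78 to −40 °C
Reagents that add atoms: none
Why: Directed vinylic lithiation at C3, between the methoxy-bearing carbon and the C4 carbonyl, by the hindered amide base, then C-acylation of the vinyllithium by the acid chloride, as known for C3 aroylation of these enol ethers; the product ketone is too hindered for a second addition.

Step 15
Reactants: 26 3-aroyl-2-methoxy enone (bis-silyl ether)
Product: 27 3-[3,4-bis(tert-butyldimethylsilyloxy)benzoyl]-1-[(2E)-3,7-dimethylocta-2,6-dien-1-yl]-2-hydroxy-6,6-dimethyl-5,7-bis(3-methylbut-2-en-1-yl)bicyclo[3.3.1]non-2-ene-4,9-dione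
Conditions: LiCl, DMSO, 120 °C; dil. HCl work-up
Reagents that add atoms: none
Why: SN2 demethylation of the vinylogous methyl ester by chloride in hot DMSO (Krapcho-type dealkylation), driven by release of the stabilised triketone enolate; the silyl ethers shield the catechol during heating, and any that fall off are removed in the next step anyway.

Step 16
Reactants: 27 bis-silyl ether of the target
Product: 28 target CNP0160101.4, 3-(3,4-dihydroxybenzoyl)-1-[(2E)-3,7-dimethylocta-2,6-dien-1-yl]-2-hydroxy-6,6-dimethyl-5,7-bis(3-methylbut-2-en-1-yl)bicyclo[3.3.1]non-2-ene-4,9-dione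
Conditions: TBAF, AcOH, THF, 0 °C
Reagents that add atoms: none
Why: Fluoride cleavage of the two aryl silyl ethers, buffered with acetic acid so that the acidic enolised triketone and the catechol are not exposed to base.

**Compound list**

1 | cyclopentane-1,3-dione | O=C1CCC(=O)C1 | starting material
2 | prenyl bromide | CC(C)=CCBr | starting material
3 | 2-(3-methylbut-2-en-1-yl)cyclopentane-1,3-dione | O=C1CCC(=O)C1CC=C(C)C | intermediate
4 | 3-methoxy-2-(3-methylbut-2-en-1-yl)cyclopent-2-en-1-one | COC1=C(CC=C(C)C)C(=O)CC1 | intermediate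
5 | RAMP, (R)-1-amino-2-(methoxymethyl)pyrrolidine | COC[C@H]1CCCN1N | starting material
6 | (E)-RAMP hydrazone of 4 | COC[C@H]1CCCN1/N=C1/C(CC=C(C)C)=C(OC)CC1 | intermediate
7 | lithium azaenolate of 6 (C5 deprotonated) | COC[C@H]1CCCN1N([Li])C1=CCC(OC)=C1CC=C(C)C | intermediate (not isolated)
8 | (E)-RAMP hydrazone of (5S)-3-methoxy-2,5-bis(3-methylbut-2-en-1-yl)cyclopent-2-en-1-one | COC[C@H]1CCCN1/N=C1/C(CC=C(C)C)=C(OC)C[C@@H]1CC=C(C)C | intermediate
9 | (S)-3-methoxy-2,5-bis(3-methylbut-2-en-1-yl)cyclopent-2-en-1-one | COC1=C(CC=C(C)C)C(=O)[C@@H](CC=C(C)C)C1 | intermediate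
10 | (5S)-3-methoxy-1-methyl-2,5-bis(3-methylbut-2-en-1-yl)cyclopent-2-en-1-ol (C1 epimers) | COC1=C(CC=C(C)C)C(C)(O)[C@@H](CC=C(C)C)C1 | intermediate (not isolated)
11 | (S)-3-methyl-2,4-bis(3-methylbut-2-en-1-yl)cyclopent-2-en-1-one | CC1=C(CC=C(C)C)C(=O)C[C@@H]1CC=C(C)C | intermediate
12 | (S)-3,3-dimethyl-2,4-bis(3-methylbut-2-en-1-yl)-1-(trimethylsilyloxy)cyclopent-1-ene | C[Si](C)(C)OC1=C(CC=C(C)C)C(C)(C)[C@@H](CC=C(C)C)C1 | intermediate
13 | diketene | C=C1CC(=O)O1 | starting material
14 | lithium enolate from 12 | [Li]OC1=C(CC=C(C)C)C(C)(C)[C@@H](CC=C(C)C)C1 | intermediate (not isolated)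
15 | C-acetoacetylated cyclopentanone as its terminal lithium enolate | C=C(O[Li])CC(=O)[C@]1(CC=C(C)C)C(C)(C)[C@@H](CC=C(C)C)CC1=O | intermediate (not isolated)
16 | (2S,3aR,7aS)-7a-hydroxy-3,3-dimethyl-2,3a-bis(3-methylbut-2-en-1-yl)hexahydroindane-4,6-dione | O[C@@]12CC(=O)CC(=O)[C@]1(CC=C(C)C)C(C)(C)[C@@H](CC=C(C)C)C2 | intermediate
17 | (1R,5S,7S)-6,6-dimethyl-5,7-bis(3-methylbut-2-en-1-yl)bicyclo[3.3.1]nonane-2,4,9-trione | [C@@H]12C[C@H](CC=C(C)C)C(C)(C)[C@@](CC=C(C)C)(C(=O)CC1=O)C2=O | intermediate
18 | 2-methoxy-6,6-dimethyl-5,7-bis(3-methylbut-2-en-1-yl)bicyclo[3.3.1]non-2-ene-4,9-dione | [C@@H]12C[C@H](CC=C(C)C)C(C)(C)[C@@](CC=C(C)C)(C(=O)C=C1OC)C2=O | intermediate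
19 | geranyl bromide | CC(C)=CCC/C(C)=C/CBr | starting material
20 | C1 bridgehead lithium compound from 18 | [Li][C@@]12C[C@H](CC=C(C)C)C(C)(C)[C@@](CC=C(C)C)(C(=O)C=C1OC)C2=O | intermediate (not isolated)
21 | 1-geranyl-2-methoxy-6,6-dimethyl-5,7-bis(3-methylbut-2-en-1-yl)bicyclo[3.3.1]non-2-ene-4,9-dione | CC(C)=CCC/C(C)=C/C[C@@]12C[C@H](CC=C(C)C)C(C)(C)[C@@](CC=C(C)C)(C(=O)C=C1OC)C2=O | intermediate
22 | 3,4-dihydroxybenzoic acid | OC(=O)c1ccc(O)c(O)c1 | starting material
23 | tert-butyldimethylsilyl 3,4-bis(tert-butyldimethylsilyloxy)benzoate | CC(C)(C)[Si](C)(C)OC(=O)c1ccc(O[Si](C)(C)C(C)(C)C)c(O[Si](C)(C)C(C)(C)C)c1 | intermediate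
24 | 3,4-bis(tert-butyldimethylsilyloxy)benzoyl chloride | ClC(=O)c1ccc(O[Si](C)(C)C(C)(C)C)c(O[Si](C)(C)C(C)(C)C)c1 | intermediate
25 | C3 lithio compound from 21 | CC(C)=CCC/C(C)=C/C[C@@]12C[C@H](CC=C(C)C)C(C)(C)[C@@](CC=C(C)C)(C(=O)C([Li])=C1OC)C2=O | intermediate (not isolated)
26 | 3-[3,4-bis(tert-butyldimethylsilyloxy)benzoyl] derivative of 21 | CC(C)=CCC/C(C)=C/C[C@@]12C[C@H](CC=C(C)C)C(C)(C)[C@@](CC=C(C)C)(C(=O)C(C(=O)c3ccc(O[Si](C)(C)C(C)(C)C)c(O[Si](C)(C)C(C)(C)C)c3)=C1OC)C2=O | intermediate
27 | bis(tert-butyldimethylsilyl) ether of the target | CC(C)=CCC/C(C)=C/C[C@@]12C[C@H](CC=C(C)C)C(C)(C)[C@@](CC=C(C)C)(C(=O)C(C(=O)c3ccc(O[Si](C)(C)C(C)(C)C)c(O[Si](C)(C)C(C)(C)C)c3)=C1O)C2=O | intermediate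
28 | CNP0160101.4 | CC(C)=CCC/C(C)=C/C[C@@]12C[C@H](CC=C(C)C)C(C)(C)[C@@](CC=C(C)C)(C(=O)C(C(=O)c3ccc(O)c(O)c3)=C1O)C2=O | target

**Step count and risks**

Total step count: 16. Longest linear sequence: 14 steps (steps 1 to 11, then 14 to 16); steps 12 and 13 prepare the aroyl chloride.

Steps most likely to fail:

Step 3. The hydrazine may attack C3 and expel methanol (vinylogous transamination) instead of condensing at the C1 carbonyl, or condensation at the deactivated carbonyl may stall. Fallback, setting out from 4: the auxiliary is dropped. Kinetic deprotonation with LiN(iPr)2 in THF at −78 °C and alkylation with prenyl bromide 2 (standard alpha-prime alkylation of a vinylogous ester) should give racemic 3-methoxy-2,5-bis(3-methylbut-2-en-1-yl)cyclopent-2-en-1-one F1. Preparative supercritical-fluid chromatography on an amylose carbamate phase then separates it into 9 and (R)-3-methoxy-2,5-bis(3-methylbut-2-en-1-yl)cyclopent-2-en-1-one F2, which can be racemised with NaOMe in MeOH and resubmitted. The route is rejoined at 9; steps 3 to 5 are bypassed.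

Step 9. The C3 iodonium ylide may persist in the basic medium without rearranging, the beta-hydroxy ketone may open by retro-aldol cleavage, or methoxide may capture the activated intermediate. Fallback, setting out from 16: oxidation and shift are separated. Brief treatment with PhI(OAc)2 and KOH (2 equiv) in MeOH at −20 °C should give the C3 phenyliodonium ylide of 16 F3, which is isolated. Protonation with CF3CO2H (1 equiv) in CH2Cl2 at −40 to 0 °C then converts the ylide into the C3-H iodonium enol, from which the neutral C9 hydroxyl drives the same C8 shift with loss of iodobenzene. The route is rejoined at 17.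

Step 8. O-acylation or proton transfer may win over C-acylation at the fully substituted enolate carbon, diketene may oligomerise, or attack may occur on the face syn to the C4 prenyl group. Fallback, setting out from 12: the silyl enol ether serves as the two-electron partner for acetylketene, released by heating 2,2,6-trimethyl-4H-1,3-dioxin-4-one in toluene at 110 °C. The hetero-Diels-Alder addition must join the ketene carbon to the prenyl-bearing carbon and should give the cis-fused 2,5,5-trimethyl-4a,6-bis(3-methylbut-2-en-1-yl)-7a-(trimethylsilyloxy)-5,6,7,7a-tetrahydrocyclopenta[b]pyran-4(4aH)-one F4. Dilute HCl in THF opens the silyl ketal to (4S)-3,3-dimethyl-2,4-bis(3-methylbut-2-en-1-yl)-2-(3-oxobutanoyl)cyclopentan-1-one F5. LiN(iPr)2 (2.2 equiv) in THF at −78 to 0 °C forms the diketone dianion, whose terminal carbon closes onto the ring ketone by aldol addition. The route is rejoined at 16.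

Further compounds
F1 | step 3 | racemic 3-methoxy-2,5-bis(3-methylbut-2-en-1-yl)cyclopent-2-en-1-one | COC1=C(CC=C(C)C)C(=O)C(CC=C(C)C)C1
F2 | step 3 | (R)-3-methoxy-2,5-bis(3-methylbut-2-en-1-yl)cyclopent-2-en-1-one | COC1=C(CC=C(C)C)C(=O)[C@H](CC=C(C)C)C1
F3 | step 9 | C3 phenyliodonium ylide of 16 | O[C@@]12CC(=O)C([I+]c3ccccc3)=C([O-])[C@]1(CC=C(C)C)C(C)(C)[C@@H](CC=C(C)C)C2
F4 | step 8 | 2,5,5-trimethyl-4a,6-bis(3-methylbut-2-en-1-yl)-7a-(trimethylsilyloxy)-5,6,7,7a-tetrahydrocyclopenta[b]pyran-4(4aH)-one | CC1=CC(=O)[C@]2(CC=C(C)C)C(C)(C)[C@@H](CC=C(C)C)C[C@]2(O[Si](C)(C)C)O1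
F5 | step 8 | (4S)-3,3-dimethyl-2,4-bis(3-methylbut-2-en-1-yl)-2-(3-oxobutanoyl)cyclopentan-1-one | CC(=O)CC(=O)[C@]1(CC=C(C)C)C(C)(C)[C@@H](CC=C(C)C)CC1=O
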